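**Strategy.** The dihydropyran is disconnected at O2. The acylal carbon C1, flanked by ring oxygen O2 and enol-ether carbon C3, is the signature of a Criegee rearrangement, so O2 is inserted into a C1–C3 bond of a bicyclo[3.3.0]octadiene whose second ring is the target's cyclopentene. Acylation of its C1 hydroperoxide with 3-methylbut-2-enoic acid makes dienyl C3 migrate from C1 to oxygen, and the carboxylate returns to C1 anti to C8, so both C1 epimers converge on the (1S) acylal. The carbocycle comes from an acyclic dienyne by singlet-oxygen ene reaction and tandem ring-closing metathesis.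

Key step: step 14

Remark: iridoid numbering (C1, O2, C3–C11) is used for the atoms of all intermediates; compounds 17–20 and 22 are mixtures of C1 epimers, which is immaterial because C1 becomes planar in step 14.

**Step 1**
Reactants: 1 rac-pent-1-en-4-yn-3-ol; 2 (Z)-1-bromoprop-1-ene
Product: 3 rac-(6Z)-octa-1,6-dien-4-yn-3-ol
Conditions: PdCl2(PPh3)2 (cat.), CuI (cat.), Et3N, THF, rt
Reagents that add atoms: none
Why: Sonogashira coupling of the terminal alkyne with the alkenyl bromide proceeds with retention of the Z geometry and tolerates the free carbinol; no stereocentre is set.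

**Step 2**
Reactants: 3 rac-(6Z)-octa-1,6-dien-4-yn-3-ol
Product: 4 (3S,6Z)-octa-1,6-dien-4-yn-3-ol
Conditions: Novozym 435 (CAL-B), vinyl acetate, MTBE, rt, stopped near half conversion; chromatography
Reagents that add atoms: none
Why: Lipase-catalysed kinetic resolution (Kazlauskas rule) should acetylate the (R)-enantiomer, whose long alkynyl arm fills the large pocket, and leave the (3S)-alcohol that becomes C7.

**Step 3**
Reactants: 4 (3S,6Z)-octa-1,6-dien-4-yn-3-ol
Product: 5 (3S,4E,6Z)-4-(tributylstannyl)octa-1,4,6-trien-3-ol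
Conditions: Bu3SnH, PdCl2(PPh3)2 (cat.), THF, 0 °C
Reagents that add atoms: tributyltin hydride, CCCC[SnH](CCCC)CCCC
Why: Pd-catalysed syn-hydrostannation of a 2-alkyn-1-ol places tin on the alkyne carbon next to the carbinol (C8, also the carbon remote from the conjugating alkene) and hydrogen on C9, which fixes the C8=C9 geometry (C7 and propenyl cis).

**Step 4**
Reactants: 5 (3S,4E,6Z)-4-(tributylstannyl)octa-1,4,6-trien-3-ol
Product: 7 (3S,4Z,6Z)-4-(hydroxymethyl)octa-1,4,6-trien-3-ol, via dilithio alkenyl alkoxide 6 (not isolated)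
Conditions: MeLi (3.2 equiv), THF, −78 to −30 °C; then CH2O (gas, from cracked paraformaldehyde), −78 to 0 °C; aq NH4Cl
Reagents that add atoms: formaldehyde, C=O
Why: Tin–lithium exchange after O-deprotonation gives a configurationally stable alkenyllithium that adds to formaldehyde with retention, so C10 is installed cis to H9.

**Step 5**
Reactants: 7 (3S,4Z,6Z)-4-(hydroxymethyl)octa-1,4,6-trien-3-ol
Product: 8 (1S)-1-[(2R,3S)-2-(hydroxymethyl)-3-[(1Z)-prop-1-en-1-yl]oxiran-2-yl]prop-2-en-1-ol
Conditions: Ti(OiPr)4, L-(+)-diisopropyl tartrate, t-BuOOH (anhydrous, isooctane), 4 Å MS, CH2Cl2, −20 °C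
Reagents that add atoms: tert-butyl hydroperoxide, CC(C)(C)OO
Why: Sharpless asymmetric epoxidation directed by the primary allylic hydroxyl (propenyl trans to CH2OH, the favourable E-type pattern) is reagent-controlled, and L-(+)-tartrate delivers oxygen to the face that gives the (2R,3S)-oxirane, i.e. the later 8α-oxygen; the vinyl and the distal propenyl alkene are not epoxidised.

**Step 6**
Reactants: 8 epoxy diol; 9 tert-butyldimethyl(prop-2-yn-1-yloxy)silane
Product: 10 (3S,4R,5S,6Z)-5-[3-(tert-butyldimethylsilyloxy)prop-1-yn-1-yl]-4-(hydroxymethyl)octa-1,6-diene-3,4-diol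
Conditions: 9, n-BuLi, toluene, 0 °C; Et2AlCl, 0 °C; then 8, toluene, 0 °C to rt; Rochelle-salt work-up
Reagents that add atoms: none
Why: A diethylalkynylalane delivered from the aluminium alkoxides opens the 2,3-epoxy alcohol at C3 (= C9, secondary and allylic) by SN2 with inversion, which sets C9 and leaves the tertiary C8 hydroxyl with retained configuration.

**Step 7**
Reactants: 10 triol; 11 3-methylbutanoyl chloride
Product: 12 (3S,4R,5S,6Z)-5-[3-(tert-butyldimethylsilyloxy)prop-1-yn-1-yl]-3,4-dihydroxy-4-[(3-methylbutanoyloxy)methyl]octa-1,6-diene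
Conditions: 2,4,6-collidine, CH2Cl2, −78 to −40 °C
Reagents that add atoms: none
Why: Low-temperature acylation selects the primary C10 hydroxyl over the secondary allylic and the tertiary hydroxyl; no stereocentre is touched.

**Step 8**
Reactants: 12 mono-ester; 13 (3S)-3-methylpentanoic acid
Product: 14 (3S,4R,5S,6Z)-5-[3-(tert-butyldimethylsilyloxy)prop-1-yn-1-yl]-4-hydroxy-4-[(3-methylbutanoyloxy)methyl]octa-1,6-dien-3-yl (3S)-3-methylpentanoate
Conditions: DCC, DMAP (cat.), CH2Cl2, 0 °C to rt
Reagents that add atoms: none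
Why: Steglich esterification acylates the secondary allylic C7 hydroxyl with retention (the acid has no α-stereocentre to epimerise) while the tertiary C8 hydroxyl stays free.

**Step 9**
Reactants: 14 silyl ether
Product: 15 (3S,4R,5S,6Z)-4-hydroxy-5-(3-hydroxyprop-1-yn-1-yl)-4-[(3-methylbutanoyloxy)methyl]octa-1,6-dien-3-yl (3S)-3-methylpentanoate
Conditions: HF·pyridine, pyridine, THF, 0 °C
Reagents that add atoms: none
Why: Buffered fluoride desilylation removes the primary silyl ether without ester cleavage or acyl migration.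

**Step 10**
Reactants: 15 propargylic alcohol
Product: 16 (3S,4R,5S,6Z)-5-(3-acetoxyprop-1-yn-1-yl)-4-hydroxy-4-[(3-methylbutanoyloxy)methyl]octa-1,6-dien-3-yl (3S)-3-methylpentanoate
Conditions: Ac2O, pyridine, CH2Cl2, 0 °C
Reagents that add atoms: acetic anhydride, CC(=O)OC(C)=O
Why: Acetylation of the primary propargylic alcohol (C11) proceeds while the hindered tertiary hydroxyl is not acylated under these conditions.

**Step 11**
Reactants: 16 dienyne triester
Product: 18 (3S,4R,5R)-5-(3-acetoxyprop-1-yn-1-yl)-4-hydroxy-6-[(2-methoxypropan-2-yl)peroxy]-4-[(3-methylbutanoyloxy)methyl]octa-1,7-dien-3-yl (3S)-3-methylpentanoate, via allylic hydroperoxide 17 (not isolated)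
Conditions: O2, tetraphenylporphyrin (cat.), visible light, CH2Cl2, −20 °C; then 2-methoxypropene, PPTS (cat.), 0 °C
Reagents that add atoms: dioxygen, O=O; 2-methoxypropene, COC(C)=C
Why: Schenck ene reaction of singlet oxygen at the only electron-rich alkene (the vinyl group beside the ester and the alkyne are inert); allylic strain holds H9 in the plane of the Z-alkene, so a methyl hydrogen is abstracted and oxygen adds to C1 (configuration uncontrolled and later erased), and the hydroperoxide is capped in the same flask as a peroxyketal.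

**Step 12**
Reactants: 18 peroxyketal dienyne
Product: 19 bicyclo[3.3.0]octa-diene peroxyketal (1,2,6,6a-tetrahydropentalene core): C1 bearing OO–C(CH3)2OCH3; C3=C4 with CH2OAc on C4; C5=C6; 7β-[(3S)-3-methylpentanoyloxy]; 8α-hydroxy; 8β-(3-methylbutanoyloxymethyl); 9β-H
Conditions: Grubbs second-generation catalyst (10 mol %), ethylene (1 atm), CH2Cl2, 40 °C
Reagents that add atoms: none
Why: Tandem ring-closing dienyne metathesis: the alkylidene formed at the C7 vinyl group closes onto the alkyne (ring B, C5=C6) and the resulting vinylcarbene at C4 captures the C3 vinyl group (ring A, C3=C4); under ethylene a cyclohexene from direct diene closure can re-enter through the alkyne, whose consumption drives the cascade, and no stereocentre is formed.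

**Step 13**
Reactants: 19 bicyclic peroxyketal
Product: 20 bicyclic C1 hydroperoxide (as 19 with OOH on C1)
Conditions: AcOH/THF/H2O (4:2:1), 0 °C to rt; used at once
Reagents that add atoms: none
Why: Mild hydrolysis of the peroxyketal protecting group frees the hydroperoxide with an acid too weak to trigger Hock cleavage or ionise the allylic esters.

**Step 14**
Reactants: 20 bicyclic C1 hydroperoxide; 21 3-methylbut-2-enoic acid
Product: 23 target (CNP0297662.1), via peroxy ester 22 (not isolated)
Conditions: DCC, CH2Cl2, −20 °C to rt, dark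
Reagents that add atoms: none
Why: DCC couples the hydroperoxide with the acid without base to give peroxy ester 22, whose O–O bond ionises with concerted 1,2-shift of the electron-rich dienyl carbon C3 from C1 to oxygen (Criegee rearrangement, the perester counterpart of Hock cleavage of allylic hydroperoxides), and the oxocarbenium/carboxylate ion pair collapses at C1 to the acylal. The six-membered ring is closed by ring expansion, i.e. insertion of O2 into the C1–C3 bond of the cyclopentene ring (new O2–C3 bond), not by a Baldwin-type cyclisation. C1 is the only new stereocentre: it is planar in the oxocarbenium ion, so both C1 epimers of 20 converge, and the carboxylate returns on the face syn to H9 and anti to the C8 branch on C9, which should give the (1S) acyloxy group. The step needs migration of C3 rather than of C9 or loss of the C1 hydrogen (Kornblum–DeLaMare oxidation to a dienone); the π-donor dienyl group has the highest migratory aptitude, and the absence of amine base and the low temperature disfavour elimination. C9 keeps its configuration because C1 never becomes a free carbonyl group, and the esters, the allylic acetate and the tertiary alcohol are untouched at near-neutral pH.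

**Compound list**

1 | rac-pent-1-en-4-yn-3-ol | C=CC(O)C#C | starting material
2 | (Z)-1-bromoprop-1-ene | C/C=C\Br | starting material
3 | rac-(6Z)-octa-1,6-dien-4-yn-3-ol | C=CC(O)C#C/C=C\C | intermediate
4 | (3S,6Z)-octa-1,6-dien-4-yn-3-ol | C=C[C@H](O)C#C/C=C\C | intermediate
5 | (3S,4E,6Z)-4-(tributylstannyl)octa-1,4,6-trien-3-ol | C=C[C@H](O)/C([Sn](CCCC)(CCCC)CCCC)=C\C=C/C | intermediate
6 | lithium (3S,4Z,6Z)-4-lithioocta-1,4,6-trien-3-olate (not isolated) | C=C[C@H](O[Li])/C([Li])=C\C=C/C | intermediate
7 | (3S,4Z,6Z)-4-(hydroxymethyl)octa-1,4,6-trien-3-ol | C=C[C@H](O)/C(CO)=C\C=C/C | intermediate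
8 | (1S)-1-[(2R,3S)-2-(hydroxymethyl)-3-[(1Z)-prop-1-en-1-yl]oxiran-2-yl]prop-2-en-1-ol | C=C[C@H](O)[C@@]1(CO)O[C@H]1/C=C\C | intermediate
9 | tert-butyldimethyl(prop-2-yn-1-yloxy)silane | C#CCO[Si](C)(C)C(C)(C)C | starting material
10 | (3S,4R,5S,6Z)-5-[3-(tert-butyldimethylsilyloxy)prop-1-yn-1-yl]-4-(hydroxymethyl)octa-1,6-diene-3,4-diol | C=C[C@H](O)[C@](O)(CO)[C@H](C#CCO[Si](C)(C)C(C)(C)C)/C=C\C | intermediate
11 | 3-methylbutanoyl chloride | CC(C)CC(=O)Cl | starting material
12 | (3S,4R,5S,6Z)-5-[3-(tert-butyldimethylsilyloxy)prop-1-yn-1-yl]-3,4-dihydroxy-4-[(3-methylbutanoyloxy)methyl]octa-1,6-diene | C=C[C@H](O)[C@](O)(COC(=O)CC(C)C)[C@H](C#CCO[Si](C)(C)C(C)(C)C)/C=C\C | intermediate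
13 | (3S)-3-methylpentanoic acid | CC[C@H](C)CC(=O)O | starting material
14 | (3S,4R,5S,6Z)-5-[3-(tert-butyldimethylsilyloxy)prop-1-yn-1-yl]-4-hydroxy-4-[(3-methylbutanoyloxy)methyl]octa-1,6-dien-3-yl (3S)-3-methylpentanoate | C=C[C@H](OC(=O)C[C@@H](C)CC)[C@](O)(COC(=O)CC(C)C)[C@H](C#CCO[Si](C)(C)C(C)(C)C)/C=C\C | intermediate
15 | (3S,4R,5S,6Z)-4-hydroxy-5-(3-hydroxyprop-1-yn-1-yl)-4-[(3-methylbutanoyloxy)methyl]octa-1,6-dien-3-yl (3S)-3-methylpentanoate | C=C[C@H](OC(=O)C[C@@H](C)CC)[C@](O)(COC(=O)CC(C)C)[C@H](C#CCO)/C=C\C | intermediate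
16 | (3S,4R,5S,6Z)-5-(3-acetoxyprop-1-yn-1-yl)-4-hydroxy-4-[(3-methylbutanoyloxy)methyl]octa-1,6-dien-3-yl (3S)-3-methylpentanoate | C=C[C@H](OC(=O)C[C@@H](C)CC)[C@](O)(COC(=O)CC(C)C)[C@H](C#CCOC(C)=O)/C=C\C | intermediate
17 | (3S,4R,5R)-5-(3-acetoxyprop-1-yn-1-yl)-6-hydroperoxy-4-hydroxy-4-[(3-methylbutanoyloxy)methyl]octa-1,7-dien-3-yl (3S)-3-methylpentanoate, C6 (iridoid C1) epimers (not isolated) | C=C[C@H](OC(=O)C[C@@H](C)CC)[C@](O)(COC(=O)CC(C)C)[C@H](C#CCOC(C)=O)C(OO)C=C | intermediate
18 | 2-methoxypropan-2-yl peroxyketal of 17 | C=C[C@H](OC(=O)C[C@@H](C)CC)[C@](O)(COC(=O)CC(C)C)[C@H](C#CCOC(C)=O)C(OOC(C)(C)OC)C=C | intermediate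
19 | bicyclo[3.3.0]octa-diene peroxyketal: C1–OO–C(CH3)2OCH3, C3=C4(CH2OAc), C5=C6, 7β-[(3S)-3-methylpentanoyloxy], 8α-OH, 8β-CH2O-isovaleryl, 9β-H (C1 epimers) | CC[C@H](C)CC(=O)O[C@H]1C=C2C(COC(C)=O)=CC(OOC(C)(C)OC)[C@@H]2[C@@]1(O)COC(=O)CC(C)C | intermediate
20 | bicyclic C1 hydroperoxide (19 with free OOH; C1 epimers) | CC[C@H](C)CC(=O)O[C@H]1C=C2C(COC(C)=O)=CC(OO)[C@@H]2[C@@]1(O)COC(=O)CC(C)C | intermediate
21 | 3-methylbut-2-enoic acid | CC(C)=CC(=O)O | starting material
22 | C1 peroxy ester of 20 with 3-methylbut-2-enoic acid (not isolated) | CC[C@H](C)CC(=O)O[C@H]1C=C2C(COC(C)=O)=CC(OOC(=O)C=C(C)C)[C@@H]2[C@@]1(O)COC(=O)CC(C)C | intermediate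
23 | CNP0297662.1: (1S,7S,8R,9S)-configured 1-O-(3-methylbut-2-enoyl), 7-O-[(3S)-3-methylpentanoyl], 10-O-(3-methylbutanoyl), 11-O-acetyl 8-hydroxy iridoid 3,5-diene | CC[C@H](C)CC(=O)O[C@H]1C=C2C(COC(C)=O)=CO[C@@H](OC(=O)C=C(C)C)[C@@H]2[C@@]1(O)COC(=O)CC(C)C | target

**Step count and risks**

Total step count: 14. Longest linear sequence: 14 steps (from 1).

Steps most likely to fail:

Step 14. The peroxy ester may lose the C1 hydrogen (elimination to a dienone) faster than C3 migrates, or the ion pair may collapse with poor facial selectivity at C1. Fallback, from 20 back to 23: treatment of 20 with trifluoroacetic anhydride and 2,6-di-tert-butylpyridine in CH2Cl2 at −78 °C should give the pertrifluoroacetate F1, the classical fast Criegee substrate, which should rearrange at once to the anomeric C1 trifluoroacetate F2. Without isolation, 3-methylbut-2-enoic acid 21 and more hindered base are added at −40 °C, so that F2 ionises to the same oxocarbenium ion and is trapped by the carboxylic acid (anomeric-trifluoroacetate donor chemistry) to give 23.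

Step 12. Direct ring closure between the two vinyl groups may outrun closure onto the alkyne, or the peroxide may shorten catalyst life. Fallback, from 18 back to 19: the diene ring closure is run on purpose with the first-generation Grubbs catalyst, which engages terminal alkenes far faster than the internal alkyne, to give the cyclohexene F3. F3 is then submitted on its own to ring-rearrangement enyne metathesis (Hoveyda–Grubbs II, ethylene, toluene, 60 °C): a ruthenium methylidene adds to the alkyne and the vinylcarbene opens the cyclohexene and closes both five-membered rings, giving 19.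

Step 4. Tin–lithium exchange next to the lithium alkoxide may be incomplete, and the alkenyllithium may be protonated or lose its geometry before it meets formaldehyde. Fallback, from 5 back to 7: iododestannylation of 5 (I2, CH2Cl2, 0 °C) should give the alkenyl iodide F4 with retention, and Stille hydroxymethylation of F4 with (tributylstannyl)methanol (Pd(PPh3)4, dioxane, 80 °C) should give 7 without any organolithium.

**Further compounds**

F1 | step 14 | C1 pertrifluoroacetate of 20 (not isolated) | CC[C@H](C)CC(=O)O[C@H]1C=C2C(COC(C)=O)=CC(OOC(=O)C(F)(F)F)[C@@H]2[C@@]1(O)COC(=O)CC(C)C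
F2 | step 14 | 1-O-trifluoroacetyl analogue of 23 | CC[C@H](C)CC(=O)O[C@H]1C=C2C(COC(C)=O)=CO[C@@H](OC(=O)C(F)(F)F)[C@@H]2[C@@]1(O)COC(=O)CC(C)C
F3 | step 12 | cyclohexene from diene ring closure of 18 (C6=C3 ring bearing C7 acyloxy, C8 OH/CH2O-isovaleryl, C9 acetoxypropynyl, C1 peroxyketal) | CC[C@H](C)CC(=O)O[C@H]1C=CC(OOC(C)(C)OC)[C@@H](C#CCOC(C)=O)[C@@]1(O)COC(=O)CC(C)C
F4 | step 4 | (3S,4E,6Z)-4-iodoocta-1,4,6-trien-3-ol | C=C[C@H](O)/C(I)=C\C=C/C
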